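**Strategy.** The plan rests on the four C–Br bonds para and ortho to the bridging ether oxygen: C4 and C6 of the dibromo ring A, C4' and C6' of the tribromo ring B (rings numbered from the carbon on the bridging oxygen; hydroxyl carbons C2 and C2'). One Lewis-acid bromination makes all four, because both hydroxyl oxygens are mesylated and only the bridging oxygen directs. The precursor is a bis(2-mesyloxyphenyl) ether already carrying the fifth bromine at C5', para to O2'; bought in with 5-bromoguaiacol, it is a spectator that blocks the site para to that sulfonate and flanks C4' and C6'. Mesylate hydrolysis ends the route.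

Key step: step 4

Remark: the target has no stereocentre and its diaryl ether bonds rotate freely, so it is one achiral compound and no step needs stereocontrol.

Step 1
Reactants: 1 5-bromo-2-methoxyphenol; 2 2-iodoanisole
Product: 3 4-bromo-1-methoxy-2-(2-methoxyphenoxy)benzene
Conditions: 2 (1.3 equiv), CuI (10 mol%), N,N-dimethylglycine·HCl (30 mol%), Cs2CO3 (2 equiv), dioxane, 90 °C
Reagents that add atoms: none
Why: Ullmann diaryl ether synthesis, in which copper should insert into the C–I bond of 2 much faster than into the electron-rich C–Br bond of 1 or 3, so the phenoxide of 1 is arylated at oxygen and the bromine is kept.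

Step 2
Reactants: 3 4-bromo-1-methoxy-2-(2-methoxyphenoxy)benzene
Product: 4 4-bromo-2-(2-hydroxyphenoxy)phenol
Conditions: BBr3 (3 equiv), CH2Cl2, −78 °C → rt; then H2O
Reagents that add atoms: none
Why: Lewis-acid ether cleavage, in which BBr3 binds each methoxy oxygen and bromide removes the methyl group by SN2, while the sp2 C–O bonds of the diaryl ether and the aryl bromide cannot react this way.

Step 3
Reactants: 4 4-bromo-2-(2-hydroxyphenoxy)phenol
Product: 5 4-bromo-2-[2-(methylsulfonyloxy)phenoxy]phenyl methanesulfonate
Conditions: MsCl (2.5 equiv), Et3N (3 equiv), CH2Cl2, 0 °C → rt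
Reagents that add atoms: methanesulfonyl chloride, CS(=O)(=O)Cl
Why: O-sulfonylation of the two phenols, the only nucleophilic sites in 4, should give the bis-mesylate cleanly.

Step 4
Reactants: 5 4-bromo-2-[2-(methylsulfonyloxy)phenoxy]phenyl methanesulfonate
Product: 9 3,4,5-tribromo-2-[2,4-dibromo-6-(methylsulfonyloxy)phenoxy]phenyl methanesulfonate, via ring-A para-bromide 6 (not isolated), via bis-para tribromide 7 (not isolated), via tetrabromide 8 (not isolated)
Conditions: Br2 (4.4 equiv), FeBr3 (20 mol%), ClCH2CH2Cl, 0 °C → 60 °C, dark; aq. Na2S2O3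
Reagents that add atoms: bromine, BrBr
Why: Four electrophilic aromatic substitutions follow one another, each by addition of FeBr3-polarised bromine to a ring and loss of a proton from the arenium ion. The oxygens on C2 and C2' are tied up by their sulfonyl groups and donate little, so the arenium ions are stabilised mainly by the bridging oxygen, first at the para carbons C4 and C4' and then at the ortho carbons C6 and C6'; the other ortho carbons already carry the mesyloxy groups. The closest known reaction type is the Lewis-acid bromination of diphenyl ether to its 2,2',4,4'-tetrabromide, combined with aryl sulfonates as weakly directing phenol surrogates. No ring is formed and no stereocentre arises. The selectivity needed is bridge-directed attack over attack para to a sulfonate: on ring B the C5' bromine occupies that carbon and is ortho to both wanted carbons, and on ring A (C6 against C5) it rests on the donor gap between a diaryl ether oxygen and a mesylated one. The last substitution at C6', between the bridge and C5'–Br, should be the slowest, hence the warming and a bromine charge kept to a small excess.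

Step 5
Reactants: 9 3,4,5-tribromo-2-[2,4-dibromo-6-(methylsulfonyloxy)phenoxy]phenyl methanesulfonate
Product: 10 3,4,5-tribromo-2-(2,4-dibromo-6-hydroxyphenoxy)phenol
Conditions: 2 M aq. NaOH (6 equiv), THF–MeOH, 50 °C; then 1 M HCl
Reagents that add atoms: none
Why: Hydrolysis of aryl sulfonate esters, in which hydroxide attacks sulfur (or forms sulfene by E1cB) and expels the well-stabilised bromophenoxides, while the unactivated aryl bromides and the diaryl ether should not be substituted at this temperature.

**Compound list**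

1 | 5-bromo-2-methoxyphenol | COc1ccc(Br)cc1O | starting material
2 | 2-iodoanisole | COc1ccccc1I | starting material
3 | 4-bromo-1-methoxy-2-(2-methoxyphenoxy)benzene | COc1ccccc1Oc1cc(Br)ccc1OC | intermediate
4 | 4-bromo-2-(2-hydroxyphenoxy)phenol | Oc1ccccc1Oc1cc(Br)ccc1O | intermediate
5 | 4-bromo-2-[2-(methylsulfonyloxy)phenoxy]phenyl methanesulfonate | CS(=O)(=O)Oc1ccccc1Oc1cc(Br)ccc1OS(C)(=O)=O | intermediate
6 | 4-bromo-2-[4-bromo-2-(methylsulfonyloxy)phenoxy]phenyl methanesulfonate | CS(=O)(=O)Oc1cc(Br)ccc1Oc1cc(Br)ccc1OS(C)(=O)=O | intermediate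
7 | 4,5-dibromo-2-[4-bromo-2-(methylsulfonyloxy)phenoxy]phenyl methanesulfonate | CS(=O)(=O)Oc1cc(Br)ccc1Oc1cc(Br)c(Br)cc1OS(C)(=O)=O | intermediate
8 | 4,5-dibromo-2-[2,4-dibromo-6-(methylsulfonyloxy)phenoxy]phenyl methanesulfonate | CS(=O)(=O)Oc1cc(Br)cc(Br)c1Oc1cc(Br)c(Br)cc1OS(C)(=O)=O | intermediate
9 | 3,4,5-tribromo-2-[2,4-dibromo-6-(methylsulfonyloxy)phenoxy]phenyl methanesulfonate | CS(=O)(=O)Oc1cc(Br)cc(Br)c1Oc1c(Br)c(Br)c(Br)cc1OS(C)(=O)=O | intermediate
10 | 3,4,5-tribromo-2-(2,4-dibromo-6-hydroxyphenoxy)phenol | Oc1cc(Br)cc(Br)c1Oc1c(O)cc(Br)c(Br)c1Br | target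

**Total step count:** 5. **Longest linear sequence:** 5 steps (1 → 10).

**Steps most likely to fail**

Step 4. The later substitutions may drift to C5 of ring A (para to the sulfonylated oxygen), stall before the crowded C6' reacts, or run on to a sixth bromine under forcing. The fallback brings the two bromines of ring A in with a building block and leaves only ring B to brominate. It sets out from 1: SNAr on 3,5-dibromo-2-fluorobenzaldehyde (K2CO3, DMF, 90 °C) should give 3,5-dibromo-2-(5-bromo-2-methoxyphenoxy)benzaldehyde F1. Baeyer–Villiger oxidation (mCPBA, CH2Cl2) should give 3,5-dibromo-2-(5-bromo-2-methoxyphenoxy)phenyl formate F2, hydrolysed in the same flask (KOH, MeOH–H2O) to 3,5-dibromo-2-(5-bromo-2-methoxyphenoxy)phenol F3. BBr3 should give 3,5-dibromo-2-(5-bromo-2-hydroxyphenoxy)phenol F4, and MsCl/Et3N should give 3,5-dibromo-2-[5-bromo-2-(methylsulfonyloxy)phenoxy]phenyl methanesulfonate F5. Br2/FeBr3 then has only C4' and C6' to substitute, both ortho to C5'–Br; it passes through 8 and comes back to the route at 9.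

Step 1. Copper may also insert into the C–Br bond of 1 or 3 and give oligomeric ethers, and the coupling of two ortho-substituted partners may be slow. The fallback is metal-free and sets out from 1: SNAr on 2-fluorobenzaldehyde (K2CO3, DMF, 100 °C) should give 2-(5-bromo-2-methoxyphenoxy)benzaldehyde F6. Baeyer–Villiger oxidation with mCPBA should give 2-(5-bromo-2-methoxyphenoxy)phenyl formate F7, cleaved in the same flask (KOH, MeOH–H2O) to 2-(5-bromo-2-methoxyphenoxy)phenol F8. BBr3 removes the single methyl group and the sequence comes back to the route at 4.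

Step 5. Hydroxide or methoxide may attack a ring carbon of the electron-poor pentabromide, displacing bromide or moving an aryl group between the neighbouring oxygens, in competition with sulfonate cleavage. The fallback uses masks that a soft nucleophile removes at room temperature and sets out from 4: 2-nitrobenzenesulfonyl chloride/Et3N should give 4-bromo-2-[2-(2-nitrophenylsulfonyloxy)phenoxy]phenyl 2-nitrobenzenesulfonate F9. Bromination as in step 4 (Br2, FeBr3) should give 3,4,5-tribromo-2-[2,4-dibromo-6-(2-nitrophenylsulfonyloxy)phenoxy]phenyl 2-nitrobenzenesulfonate F10. Thiophenol/K2CO3 in DMF at rt then removes both masks by ipso-substitution on the nitroarene with loss of SO2, and the sequence comes back to the route at 10.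

**Further compounds**

F1 | step 4 | 3,5-dibromo-2-(5-bromo-2-methoxyphenoxy)benzaldehyde | COc1ccc(Br)cc1Oc1c(Br)cc(Br)cc1C=O
F2 | step 4 | 3,5-dibromo-2-(5-bromo-2-methoxyphenoxy)phenyl formate | COc1ccc(Br)cc1Oc1c(Br)cc(Br)cc1OC=O
F3 | step 4 | 3,5-dibromo-2-(5-bromo-2-methoxyphenoxy)phenol | COc1ccc(Br)cc1Oc1c(Br)cc(Br)cc1O
F4 | step 4 | 3,5-dibromo-2-(5-bromo-2-hydroxyphenoxy)phenol | Oc1ccc(Br)cc1Oc1c(Br)cc(Br)cc1O
F5 | step 4 | 3,5-dibromo-2-[5-bromo-2-(methylsulfonyloxy)phenoxy]phenyl methanesulfonate | CS(=O)(=O)Oc1ccc(Br)cc1Oc1c(Br)cc(Br)cc1OS(C)(=O)=O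
F6 | step 1 | 2-(5-bromo-2-methoxyphenoxy)benzaldehyde | COc1ccc(Br)cc1Oc1ccccc1C=O
F7 | step 1 | 2-(5-bromo-2-methoxyphenoxy)phenyl formate | COc1ccc(Br)cc1Oc1ccccc1OC=O
F8 | step 1 | 2-(5-bromo-2-methoxyphenoxy)phenol | COc1ccc(Br)cc1Oc1ccccc1O
F9 | step 5 | 4-bromo-2-[2-(2-nitrophenylsulfonyloxy)phenoxy]phenyl 2-nitrobenzenesulfonate | O=[N+]([O-])c1ccccc1S(=O)(=O)Oc1ccccc1Oc1cc(Br)ccc1OS(=O)(=O)c1ccccc1[N+](=O)[O-]
F10 | step 5 | 3,4,5-tribromo-2-[2,4-dibromo-6-(2-nitrophenylsulfonyloxy)phenoxy]phenyl 2-nitrobenzenesulfonate | O=[N+]([O-])c1ccccc1S(=O)(=O)Oc1cc(Br)cc(Br)c1Oc1c(Br)c(Br)c(Br)cc1OS(=O)(=O)c1ccccc1[N+](=O)[O-]
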